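**Retrosynthetic overview**
- The last two steps remove the silyl ether and the two phenol benzyl ethers.
- Key disconnection: the oxolane C3–C4 bond. Oxolane C3 carries CH2OH and is bonded to C4, which carries the CH2 arm to the benzene ring of the dihydrobenzofuran (ring B). A C3 radical released from an epoxide spanning C3 and the CH2O carbon can therefore close onto a cinnamyl ether alkene (C4=CH–ring B) tethered through O1 to C2, which bears ring A (the 3-oxy-4-methoxyphenyl ring).
- The epoxy cinnamyl ether comes from a Williamson union of an epoxy alcohol (Sharpless kinetic resolution of the vinyl carbinol of O-benzylisovanillin) with a cinnamyl bromide (Stille coupling on a 6-bromodihydrobenzofuran).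
- The dihydrobenzofuran comes from an Evans syn-aldol, which sets C3, followed by acid-mediated closure of the phenol onto the benzylic carbinol, which sets trans C2. The arylacetic acid comes from 4-bromo-2-fluoro-6-methoxybenzaldehyde by SNAr and one-carbon homologation.
- Ring order: the dihydrofuran ring of the benzofuran is closed first (step 8), the oxolane last (step 15).

Key step: step 15

Remark: the epoxide carbon of 25 and 26 becomes a planar radical in step 15, so only the carbinol carbon of 25 has to be configurationally pure.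

**Route**

Step 1
Reactants: 1 4-bromo-2-fluoro-6-methoxybenzaldehyde
Product: 2 4-bromo-2-methoxy-6-(prop-2-en-1-yloxy)benzaldehyde
Conditions: allyl alcohol, Cs2CO3, DMF, 60 °C
Reagents that add atoms: allyl alcohol, C=CCO
Why: Nucleophilic aromatic substitution (SNAr), in which the fluoride ortho to the formyl group is displaced through a Meisenheimer adduct while the bromide para to it is a much poorer leaving group in this mechanism.

Step 2
Reactants: 2 4-bromo-2-methoxy-6-(prop-2-en-1-yloxy)benzaldehyde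
Product: 4 2-[4-bromo-2-methoxy-6-(prop-2-en-1-yloxy)phenyl]acetonitrile, via tosylalkenyl formamide 3 (not isolated)
Conditions: TosMIC, KOtBu, DME, −35 °C; then MeOH, reflux
Reagents that add atoms: tosylmethyl isocyanide (TosMIC), Cc1ccc(cc1)S(=O)(=O)C[N+]#[C-]
Why: Van Leusen reductive cyanation, in which the TosMIC anion adds to the aldehyde, the oxazoline opens to 3, and methanolysis expels formate and sulfinate to leave the nitrile one carbon longer; no stereocenter is formed.

Step 3
Reactants: 4 2-[4-bromo-2-methoxy-6-(prop-2-en-1-yloxy)phenyl]acetonitrile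
Product: 6 2-[4-bromo-2-methoxy-6-(prop-2-en-1-yloxy)phenyl]acetic acid, via primary amide 5 (not isolated)
Conditions: KOH, EtOH/H2O, reflux; then aq. HCl to pH 2
Reagents that add atoms: potassium hydroxide, [K+].[OH-]; water, O
Why: Base hydrolysis of a nitrile through the amide, under which the aryl allyl ether and the aryl bromide should be inert.

Step 4
Reactants: 6 2-[4-bromo-2-methoxy-6-(prop-2-en-1-yloxy)phenyl]acetic acid; 7 (S)-4-benzyl-1,3-oxazolidin-2-one
Product: 9 (S)-4-benzyl-3-{2-[4-bromo-2-methoxy-6-(prop-2-en-1-yloxy)phenyl]acetyl}-1,3-oxazolidin-2-one, via mixed pivalic anhydride 8 (not isolated)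
Conditions: t-BuCOCl, Et3N, THF, −20 °C; then LiCl, 7, rt
Reagents that add atoms: none
Why: N-acylation of the Evans auxiliary through a mixed anhydride (LiCl/Et3N variant), which avoids an acid chloride that would lose HCl to a ketene.

Step 5
Reactants: 9 (S)-4-benzyl-3-{2-[4-bromo-2-methoxy-6-(prop-2-en-1-yloxy)phenyl]acetyl}-1,3-oxazolidin-2-one; 10 4-(benzyloxy)-3-methoxybenzaldehyde
Product: 13 (2S,3S)-syn-aldol imide, via Z-boron enolate 11 (not isolated), via boron aldolate 12 (not isolated)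
Conditions: Bu2BOTf, iPr2NEt, CH2Cl2, −78 to 0 °C; 10, −78 to 0 °C; then pH 7 buffer, MeOH, H2O2, 0 °C
Reagents that add atoms: none
Why: Evans syn-aldol reaction, in which the Z-boron enolate reacts through a Zimmerman–Traxler chair on the face away from the benzyl group of the (S)-auxiliary, setting the aryl-bearing carbon as S (the later benzofuran C3) and the carbinol carbon as S.

Step 6
Reactants: 13 (2S,3S)-syn-aldol imide
Product: 14 (1S,2R)-1-[4-(benzyloxy)-3-methoxyphenyl]-2-[4-bromo-2-methoxy-6-(prop-2-en-1-yloxy)phenyl]propane-1,3-diol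
Conditions: LiBH4, MeOH (1.1 equiv), THF, 0 °C
Reagents that add atoms: none
Why: Reductive cleavage of the N-acyl oxazolidinone by hydride attack on the exocyclic carbonyl, which should leave both stereocenters, the aryl bromide and the allyl ether untouched (the descriptor of the aryl-bearing carbon changes from S to R only because the priorities change).

Step 7
Reactants: 14 (1S,2R)-1-[4-(benzyloxy)-3-methoxyphenyl]-2-[4-bromo-2-methoxy-6-(prop-2-en-1-yloxy)phenyl]propane-1,3-diol
Product: 15 (1S,2R)-1-[4-(benzyloxy)-3-methoxyphenyl]-2-(4-bromo-2-hydroxy-6-methoxyphenyl)propane-1,3-diol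
Conditions: Pd(PPh3)4 (5 mol%), morpholine, THF, rt
Reagents that add atoms: none
Why: Tsuji–Trost deallylation, in which zerovalent palladium ionises the aryl allyl ether at room temperature, well below the temperature at which it inserts into the aryl bromide, and morpholine takes up the allyl group.

Step 8
Reactants: 15 (1S,2R)-1-[4-(benzyloxy)-3-methoxyphenyl]-2-(4-bromo-2-hydroxy-6-methoxyphenyl)propane-1,3-diol
Product: 17 [(2S,3R)-2-[4-(benzyloxy)-3-methoxyphenyl]-6-bromo-4-methoxy-2,3-dihydro-1-benzofuran-3-yl]methanol, via benzylic cation 16 (not isolated)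
Conditions: p-TsOH·H2O (10 mol%), MeCN, 0 °C to rt
Reagents that add atoms: none
Why: Acid-catalysed SN1 etherification, in which the para-benzyloxy group stabilises the benzylic cation, the ortho phenol closes the five-membered ring (5-exo), and closure anti to the CH2OH group, reversible under the acid, should give the trans isomer, so that C2 (S) is set by C3 (R).

Step 9
Reactants: 17 [(2S,3R)-2-[4-(benzyloxy)-3-methoxyphenyl]-6-bromo-4-methoxy-2,3-dihydro-1-benzofuran-3-yl]methanol
Product: 18 tert-butyldimethylsilyl ether of 17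
Conditions: TBSCl, imidazole, DMF, rt
Reagents that add atoms: tert-butyldimethylsilyl chloride, CC(C)(C)[Si](C)(C)Cl
Why: Silylation of the only free hydroxyl group, which masks it for the bromination and alkylation that follow.

Step 10
Reactants: 18 tert-butyldimethylsilyl ether of 17; 19 (E)-3-(tributylstannyl)prop-2-en-1-ol
Product: 20 (E)-3-[(2S,3R)-2-[4-(benzyloxy)-3-methoxyphenyl]-3-{[(tert-butyldimethylsilyl)oxy]methyl}-4-methoxy-2,3-dihydro-1-benzofuran-6-yl]prop-2-en-1-ol
Conditions: Pd(PPh3)4 (5 mol%), toluene, 100 °C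
Reagents that add atoms: none
Why: Stille coupling of the unhindered aryl bromide with the vinylstannane, which transfers the hydroxypropenyl group with retention of the E geometry.

Step 11
Reactants: 20 (E)-cinnamyl alcohol of the (2S,3R)-benzofuran
Product: 21 (E)-cinnamyl bromide of the (2S,3R)-benzofuran
Conditions: CBr4, PPh3, CH2Cl2, 0 °C
Reagents that add atoms: carbon tetrabromide, BrC(Br)(Br)Br
Why: Appel reaction under neutral conditions, which should convert the primary allylic alcohol to the bromide without touching the silyl ether or the benzylic ethers; the bromide is used without storage.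

Step 12
Reactants: 22 3-(benzyloxy)-4-methoxybenzaldehyde; 23 vinylmagnesium bromide
Product: 24 rac-1-[3-(benzyloxy)-4-methoxyphenyl]prop-2-en-1-ol
Conditions: THF, −10 to 0 °C; then H2O
Reagents that add atoms: none
Why: Grignard 1,2-addition to the aldehyde, which gives the racemic allylic alcohol that the next step resolves.

Step 13
Reactants: 24 rac-1-[3-(benzyloxy)-4-methoxyphenyl]prop-2-en-1-ol
Product: 25 (S)-[3-(benzyloxy)-4-methoxyphenyl][(2R)-oxiran-2-yl]methanol
Conditions: Ti(OiPr)4 (20 mol%), L-(+)-diisopropyl tartrate (24 mol%), t-BuOOH (0.45 equiv), 4 Å molecular sieves, CH2Cl2, −20 °C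
Reagents that add atoms: tert-butyl hydroperoxide, CC(C)(C)OO
Why: Sharpless kinetic resolution, in which the L-(+)-tartrate catalyst epoxidises the (R)-enantiomer of 24 much faster than the (S)-enantiomer and on the face that gives the erythro epoxy alcohol, so that stopping below half conversion should give 25 with the S carbinol carbon and the R epoxide carbon, the unreacted (S)-alcohol being removed by chromatography.

Step 14
Reactants: 25 (S)-[3-(benzyloxy)-4-methoxyphenyl][(2R)-oxiran-2-yl]methanol; 21 (E)-cinnamyl bromide of the (2S,3R)-benzofuran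
Product: 26 epoxy cinnamyl ether (S at the carbinol carbon; R at the epoxide carbon; E alkene; 2S,3R benzofuran)
Conditions: NaH, THF, 0 °C; then 21, Bu4NI (10 mol%), THF/DMSO, 0 °C to rt
Reagents that add atoms: none
Why: Williamson ether synthesis, in which the sodium alkoxide of 25 displaces the primary allylic bromide by SN2 at a temperature low enough to hold back Payne rearrangement, and no stereocenter is touched.

Step 15
Reactants: 26 epoxy cinnamyl ether
Product: 30 [(2R,3S,4S)-2-[3-(benzyloxy)-4-methoxyphenyl]-4-{[(2S,3R)-2-[4-(benzyloxy)-3-methoxyphenyl]-3-{[(tert-butyldimethylsilyl)oxy]methyl}-4-methoxy-2,3-dihydro-1-benzofuran-6-yl]methyl}oxolan-3-yl]methanol, via titanoxy alkyl radical 27 (not isolated), via cyclised benzylic radical 28 (not isolated), via benzyltitanium alkoxide 29 (not isolated)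
Conditions: Cp2TiCl2 (3 equiv), Zn dust, THF, rt (green Cp2TiCl), added slowly to 26 in THF, rt; then 1 M HCl, 0 °C
Reagents that add atoms: none
Why: Cp2TiCl, trivalent titanium made in the flask from Cp2TiCl2 and zinc, transfers one electron to the epoxide, whose bond from oxygen to the more substituted carbon breaks to give the secondary radical 27 at the future C3 with a titanium alkoxide on the CH2O carbon (Nugent–RajanBabu epoxide opening). The radical adds to the near carbon of the cinnamyl ether alkene in a 5-exo-trig radical cyclisation that forms the C3–C4 bond and closes the oxolane ring, and the benzylic radical 28 is reduced by a second Cp2TiCl to the benzyltitanium 29, which the acid work-up protonates to the CH2 arm and the free CH2OH. The closest known reaction type is the Cp2TiCl-mediated cyclisation of epoxy cinnamyl ethers to 2-aryl-3-(hydroxymethyl)-4-benzyloxolanes. Both new stereocenters are controlled by the C2 carbinol carbon: in the chair-like (Beckwith–Houk) transition state the C2 aryl group sits pseudo-equatorial, the CH2O–titanium group on the radical carbon turns away from it (2,3-trans, C3 S), and the alkene arm lies cis to that group (3,4-cis, C4 S). The step needs this 2,3-trans-3,4-cis diastereoselectivity and needs ring closure to outrun reduction of 27; the conjugated acceptor, which makes closure fast and gives a stabilised benzylic radical, and the slow addition, which keeps Cp2TiCl dilute, should secure the second, and the planar radical makes the epoxide configuration of 26 irrelevant.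

Step 16
Reactants: 30 silyl-protected bis-benzyl oxolane
Product: 31 [(2R,3S,4S)-2-[3-(benzyloxy)-4-methoxyphenyl]-4-{[(2S,3R)-2-[4-(benzyloxy)-3-methoxyphenyl]-3-(hydroxymethyl)-4-methoxy-2,3-dihydro-1-benzofuran-6-yl]methyl}oxolan-3-yl]methanol
Conditions: Bu4NF, THF, rt
Reagents that add atoms: none
Why: Fluoride-mediated desilylation, driven by the strong Si–F bond, which should free the benzofuran CH2OH without affecting any stereocenter.

Step 17
Reactants: 31 bis-benzyl ether diol
Product: 32 5-[(2R,3S,4S)-3-(hydroxymethyl)-4-{[(2S,3R)-2-(4-hydroxy-3-methoxyphenyl)-3-(hydroxymethyl)-4-methoxy-2,3-dihydro-1-benzofuran-6-yl]methyl}oxolan-2-yl]-2-methoxyphenol (CNP0242386.1)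
Conditions: H2 (1 atm), 10% Pd/C, EtOAc/EtOH, rt, stopped after uptake of two equivalents
Reagents that add atoms: none
Why: Catalytic hydrogenolysis, in which the two primary benzyl aryl ethers should be cleaved much faster than the secondary, ring-bound benzylic C–O bonds of the oxolane and the dihydrobenzofuran, so the five stereocenters are kept.

**Compound list**

1 | 4-bromo-2-fluoro-6-methoxybenzaldehyde | COc1cc(Br)cc(F)c1C=O | starting material
2 | 4-bromo-2-methoxy-6-(prop-2-en-1-yloxy)benzaldehyde | COc1cc(Br)cc(OCC=C)c1C=O | intermediate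
3 | N-{2-[4-bromo-2-methoxy-6-(prop-2-en-1-yloxy)phenyl]-1-tosylethenyl}formamide | COc1cc(Br)cc(OCC=C)c1C=C(NC=O)S(=O)(=O)c1ccc(C)cc1 | intermediate
4 | 2-[4-bromo-2-methoxy-6-(prop-2-en-1-yloxy)phenyl]acetonitrile | COc1cc(Br)cc(OCC=C)c1CC#N | intermediate
5 | 2-[4-bromo-2-methoxy-6-(prop-2-en-1-yloxy)phenyl]acetamide | COc1cc(Br)cc(OCC=C)c1CC(N)=O | intermediate
6 | 2-[4-bromo-2-methoxy-6-(prop-2-en-1-yloxy)phenyl]acetic acid | COc1cc(Br)cc(OCC=C)c1CC(=O)O | intermediate
7 | (S)-4-benzyl-1,3-oxazolidin-2-one | O=C1OC[C@H](Cc2ccccc2)N1 | starting material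
8 | mixed anhydride of 6 with pivalic acid | COc1cc(Br)cc(OCC=C)c1CC(=O)OC(=O)C(C)(C)C | intermediate
9 | (S)-4-benzyl-3-{2-[4-bromo-2-methoxy-6-(prop-2-en-1-yloxy)phenyl]acetyl}-1,3-oxazolidin-2-one | COc1cc(Br)cc(OCC=C)c1CC(=O)N1C(=O)OC[C@@H]1Cc1ccccc1 | intermediate
10 | 4-(benzyloxy)-3-methoxybenzaldehyde | COc1cc(C=O)ccc1OCc1ccccc1 | starting material
11 | Z-dibutylboron enolate of 9 | CCCCB(CCCC)O/C(=C\c1c(OC)cc(Br)cc1OCC=C)N1C(=O)OC[C@@H]1Cc1ccccc1 | intermediate
12 | O-dibutylboryl aldolate of 13 | O=C(N1C(=O)OC[C@@H]1Cc1ccccc1)[C@@H](c1c(OC)cc(Br)cc1OCC=C)[C@H](OB(CCCC)CCCC)c1ccc(OCc2ccccc2)c(OC)c1 | intermediate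
13 | (S)-4-benzyl-3-[(2S,3S)-3-[4-(benzyloxy)-3-methoxyphenyl]-2-[4-bromo-2-methoxy-6-(prop-2-en-1-yloxy)phenyl]-3-hydroxypropanoyl]-1,3-oxazolidin-2-one | O=C(N1C(=O)OC[C@@H]1Cc1ccccc1)[C@@H](c1c(OC)cc(Br)cc1OCC=C)[C@H](O)c1ccc(OCc2ccccc2)c(OC)c1 | intermediate
14 | (1S,2R)-1-[4-(benzyloxy)-3-methoxyphenyl]-2-[4-bromo-2-methoxy-6-(prop-2-en-1-yloxy)phenyl]propane-1,3-diol | OC[C@@H](c1c(OC)cc(Br)cc1OCC=C)[C@H](O)c1ccc(OCc2ccccc2)c(OC)c1 | intermediate
15 | (1S,2R)-1-[4-(benzyloxy)-3-methoxyphenyl]-2-(4-bromo-2-hydroxy-6-methoxyphenyl)propane-1,3-diol | OC[C@@H](c1c(OC)cc(Br)cc1O)[C@H](O)c1ccc(OCc2ccccc2)c(OC)c1 | intermediate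
16 | benzylic cation formed from 15 by loss of water at C1 | OC[C@@H](c1c(OC)cc(Br)cc1O)[CH+]c1ccc(OCc2ccccc2)c(OC)c1 | intermediate
17 | [(2S,3R)-2-[4-(benzyloxy)-3-methoxyphenyl]-6-bromo-4-methoxy-2,3-dihydro-1-benzofuran-3-yl]methanol | Brc1cc(OC)c2c(c1)O[C@H](c1ccc(OCc3ccccc3)c(OC)c1)[C@H]2CO | intermediate
18 | {[(2S,3R)-2-[4-(benzyloxy)-3-methoxyphenyl]-6-bromo-4-methoxy-2,3-dihydro-1-benzofuran-3-yl]methoxy}(tert-butyl)dimethylsilane | Brc1cc(OC)c2c(c1)O[C@H](c1ccc(OCc3ccccc3)c(OC)c1)[C@H]2CO[Si](C)(C)C(C)(C)C | intermediate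
19 | (E)-3-(tributylstannyl)prop-2-en-1-ol | CCCC[Sn](CCCC)(CCCC)/C=C/CO | starting material
20 | (E)-3-[(2S,3R)-2-[4-(benzyloxy)-3-methoxyphenyl]-3-{[(tert-butyldimethylsilyl)oxy]methyl}-4-methoxy-2,3-dihydro-1-benzofuran-6-yl]prop-2-en-1-ol | OC/C=C/c1cc(OC)c2c(c1)O[C@H](c1ccc(OCc3ccccc3)c(OC)c1)[C@H]2CO[Si](C)(C)C(C)(C)C | intermediate
21 | {[(2S,3R)-2-[4-(benzyloxy)-3-methoxyphenyl]-6-[(E)-3-bromoprop-1-en-1-yl]-4-methoxy-2,3-dihydro-1-benzofuran-3-yl]methoxy}(tert-butyl)dimethylsilane | BrC/C=C/c1cc(OC)c2c(c1)O[C@H](c1ccc(OCc3ccccc3)c(OC)c1)[C@H]2CO[Si](C)(C)C(C)(C)C | intermediate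
22 | 3-(benzyloxy)-4-methoxybenzaldehyde | COc1ccc(C=O)cc1OCc1ccccc1 | starting material
23 | vinylmagnesium bromide | C=C[Mg]Br | starting material
24 | rac-1-[3-(benzyloxy)-4-methoxyphenyl]prop-2-en-1-ol | COc1ccc(C(O)C=C)cc1OCc1ccccc1 | intermediate
25 | (S)-[3-(benzyloxy)-4-methoxyphenyl][(2R)-oxiran-2-yl]methanol | COc1ccc([C@H](O)[C@H]2CO2)cc1OCc1ccccc1 | intermediate
26 | (2R)-2-[(S)-[3-(benzyloxy)-4-methoxyphenyl]({(2E)-3-[(2S,3R)-2-[4-(benzyloxy)-3-methoxyphenyl]-3-{[(tert-butyldimethylsilyl)oxy]methyl}-4-methoxy-2,3-dihydro-1-benzofuran-6-yl]prop-2-en-1-yl}oxy)methyl]oxirane | COc1ccc([C@H](OC/C=C/c2cc(OC)c3c(c2)O[C@H](c2ccc(OCc4ccccc4)c(OC)c2)[C@H]3CO[Si](C)(C)C(C)(C)C)[C@H]2CO2)cc1OCc1ccccc1 | intermediate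
27 | secondary alkyl radical from 26 with an O–TiCp2Cl group on the former epoxide CH2 | COc1ccc([C@H](OC/C=C/c2cc(OC)c3c(c2)O[C@H](c2ccc(OCc4ccccc4)c(OC)c2)[C@H]3CO[Si](C)(C)C(C)(C)C)[CH]CO[Ti](Cl)(C2C=CC=C2)C2C=CC=C2)cc1OCc1ccccc1 | intermediate
28 | (2R,3S,4S)-oxolane with a benzylic radical on the arm at C4 and CH2O–TiCp2Cl at C3 | COc1ccc([C@@H]2OC[C@@H]([CH]c3cc(OC)c4c(c3)O[C@H](c3ccc(OCc5ccccc5)c(OC)c3)[C@H]4CO[Si](C)(C)C(C)(C)C)[C@H]2CO[Ti](Cl)(C2C=CC=C2)C2C=CC=C2)cc1OCc1ccccc1 | intermediate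
29 | (2R,3S,4S)-oxolane with a benzylic C–TiCp2Cl on the arm at C4 and CH2O–TiCp2Cl at C3 | COc1ccc([C@@H]2OC[C@@H](C([Ti](Cl)(C3C=CC=C3)C3C=CC=C3)c3cc(OC)c4c(c3)O[C@H](c3ccc(OCc5ccccc5)c(OC)c3)[C@H]4CO[Si](C)(C)C(C)(C)C)[C@H]2CO[Ti](Cl)(C2C=CC=C2)C2C=CC=C2)cc1OCc1ccccc1 | intermediate
30 | [(2R,3S,4S)-2-[3-(benzyloxy)-4-methoxyphenyl]-4-{[(2S,3R)-2-[4-(benzyloxy)-3-methoxyphenyl]-3-{[(tert-butyldimethylsilyl)oxy]methyl}-4-methoxy-2,3-dihydro-1-benzofuran-6-yl]methyl}oxolan-3-yl]methanol | COc1ccc([C@@H]2OC[C@@H](Cc3cc(OC)c4c(c3)O[C@H](c3ccc(OCc5ccccc5)c(OC)c3)[C@H]4CO[Si](C)(C)C(C)(C)C)[C@H]2CO)cc1OCc1ccccc1 | intermediate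
31 | [(2R,3S,4S)-2-[3-(benzyloxy)-4-methoxyphenyl]-4-{[(2S,3R)-2-[4-(benzyloxy)-3-methoxyphenyl]-3-(hydroxymethyl)-4-methoxy-2,3-dihydro-1-benzofuran-6-yl]methyl}oxolan-3-yl]methanol | COc1ccc([C@@H]2OC[C@@H](Cc3cc(OC)c4c(c3)O[C@H](c3ccc(OCc5ccccc5)c(OC)c3)[C@H]4CO)[C@H]2CO)cc1OCc1ccccc1 | intermediate
32 | 5-[(2R,3S,4S)-3-(hydroxymethyl)-4-{[(2S,3R)-2-(4-hydroxy-3-methoxyphenyl)-3-(hydroxymethyl)-4-methoxy-2,3-dihydro-1-benzofuran-6-yl]methyl}oxolan-2-yl]-2-methoxyphenol (CNP0242386.1) | COc1ccc([C@@H]2OC[C@@H](Cc3cc(OC)c4c(c3)O[C@H](c3ccc(O)c(OC)c3)[C@H]4CO)[C@H]2CO)cc1O | target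

**Step count and risks**

Total step count: 17. Longest linear sequence: 15 (steps 1–11, then 14–17).

Steps most likely to fail:

1. Step 15. The facial discrimination in the ring closure may be incomplete, so that the 3,4-trans isomer forms alongside the wanted one. Radical 27 may also be reduced by a second Cp2TiCl before it cyclises, which leads to β-elimination and loss of the oxygen function. The fallback sets out from 18 and 25 and comes back at 32. Sonogashira coupling of 18 with propargyl alcohol (PdCl2(PPh3)2, CuI, Et3N) should give the arylpropynol F1, and CBr4/PPh3 the propargylic bromide F2. Alkylation of 25 with F2 (NaH, THF) should give the epoxy propargyl ether F3. Cp2TiCl2/Zn then closes the ring 5-exo-dig onto the alkyne, and the vinyl radical takes hydrogen from THF, giving the 4-benzylidene oxolane F4; here only the 2,3-trans relation has to come from the radical step. Bu4NF gives the diol F5. Hydrogenation over 10% Pd/C should add hydrogen to the exocyclic alkene from the face away from the C3 CH2OH group, which sets the 3,4-cis relation, and should remove both benzyl groups in the same operation to give 32.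

2. Step 14. The alkoxide of 25 may undergo Payne rearrangement (epoxide migration to the benzylic position) faster than it is alkylated by a bulky bromide that is used near 1:1, and the allylic bromide may decompose. The fallback sets out from 25 and 18 and comes back at 26. Allylation of 25 with excess allyl bromide and Ag2O, in which no free alkoxide is formed, should give the allyl ether F6. Suzuki coupling of 18 with potassium vinyltrifluoroborate (PdCl2(dppf), Cs2CO3, THF/H2O) should give the vinylarene F7. Cross-metathesis of F6 with F7 using the second-generation Hoveyda–Grubbs catalyst should give the E-configured ether 26.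

3. Step 2. Addition of the TosMIC anion to the hindered, electron-rich aldehyde may be slow, and the adduct may be diverted to an oxazole instead of losing formate. The fallback sets out from 2 and comes back at 6. Wittig reaction with the ylide from (methoxymethyl)triphenylphosphonium chloride and KHMDS should give the enol ether F8, hydrolysis with aqueous HCl in THF the arylacetaldehyde F9, and Pinnick oxidation (NaClO2, NaH2PO4, 2-methyl-2-butene) the acid 6.

Further compounds
F1 | step 15 | 3-[(2S,3R)-2-[4-(benzyloxy)-3-methoxyphenyl]-3-{[(tert-butyldimethylsilyl)oxy]methyl}-4-methoxy-2,3-dihydro-1-benzofuran-6-yl]prop-2-yn-1-ol | OCC#Cc1cc(OC)c2c(c1)O[C@H](c1ccc(OCc3ccccc3)c(OC)c1)[C@H]2CO[Si](C)(C)C(C)(C)C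
F2 | step 15 | {[(2S,3R)-2-[4-(benzyloxy)-3-methoxyphenyl]-6-(3-bromoprop-1-yn-1-yl)-4-methoxy-2,3-dihydro-1-benzofuran-3-yl]methoxy}(tert-butyl)dimethylsilane | BrCC#Cc1cc(OC)c2c(c1)O[C@H](c1ccc(OCc3ccccc3)c(OC)c1)[C@H]2CO[Si](C)(C)C(C)(C)C
F3 | step 15 | epoxy propargyl ether of 25 with F2 (S carbinol carbon, R epoxide carbon) | COc1ccc([C@H](OCC#Cc2cc(OC)c3c(c2)O[C@H](c2ccc(OCc4ccccc4)c(OC)c2)[C@H]3CO[Si](C)(C)C(C)(C)C)[C@H]2CO2)cc1OCc1ccccc1
F4 | step 15 | [(2R,3S)-2-[3-(benzyloxy)-4-methoxyphenyl]-4-(arylmethylidene)oxolan-3-yl]methanol, aryl being the silyl-protected (2S,3R)-benzofuran-6-yl group | COc1ccc([C@@H]2OCC(=Cc3cc(OC)c4c(c3)O[C@H](c3ccc(OCc5ccccc5)c(OC)c3)[C@H]4CO[Si](C)(C)C(C)(C)C)[C@H]2CO)cc1OCc1ccccc1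
F5 | step 15 | desilylated diol of F4 | COc1ccc([C@@H]2OCC(=Cc3cc(OC)c4c(c3)O[C@H](c3ccc(OCc5ccccc5)c(OC)c3)[C@H]4CO)[C@H]2CO)cc1OCc1ccccc1
F6 | step 14 | (2R)-2-[(S)-[3-(benzyloxy)-4-methoxyphenyl](prop-2-en-1-yloxy)methyl]oxirane | COc1ccc([C@H](OCC=C)[C@H]2CO2)cc1OCc1ccccc1
F7 | step 14 | {[(2S,3R)-2-[4-(benzyloxy)-3-methoxyphenyl]-6-ethenyl-4-methoxy-2,3-dihydro-1-benzofuran-3-yl]methoxy}(tert-butyl)dimethylsilane | C=Cc1cc(OC)c2c(c1)O[C@H](c1ccc(OCc3ccccc3)c(OC)c1)[C@H]2CO[Si](C)(C)C(C)(C)C
F8 | step 2 | 5-bromo-1-methoxy-2-(2-methoxyethenyl)-3-(prop-2-en-1-yloxy)benzene | COC=Cc1c(OC)cc(Br)cc1OCC=C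
F9 | step 2 | 2-[4-bromo-2-methoxy-6-(prop-2-en-1-yloxy)phenyl]acetaldehyde | COc1cc(Br)cc(OCC=C)c1CC=O
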